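# Design of a total synthesis of CNP0103636.1 through a pyrone-to-arene construction of ring A of unit 4

## The problem

The target 30 is a linear tetraflavanoid. Epicatechin (unit 1) is bonded through C4 to C6 of epiafzelechin (unit 2), unit 2 through C4 to C8 of epicatechin (unit 3), and unit 3 through C4 to C6 of a terminal epicatechin (unit 4). Three aryl–C4 bonds must be formed, and two of them go to C6 of a ring A, the position a flavanyl cation attacks only in minor amount while C8 is free. There are eleven stereocentres: C2 and C3 of every unit (all 2R,3R, 2,3-cis) and C4 of units 1–3 (all 3,4-trans). Each C4 centre can be governed by its neighbouring C3 substituent, because a nucleophile adds to the C4 cation anti to it. Nothing relays chirality from one unit to the next, so every unit must bring its own C2 and C3. The fifteen phenols and four secondary alcohols make the free compound air-sensitive; the interflavan bonds cleave in acid, and free flavan-3-ols epimerise at C2 in base. All oxygens are therefore carried as benzyl ethers and released once, by neutral hydrogenolysis. The feature that opens the key step is ring A of unit 4: oxygen on C5, C7 and C8a alternates with C4a, C6 and C8, the pattern of a cyclised triketide. 4-Hydroxy-6-methyl-2-pyrone (4) holds the same carbons in masked form. Its single nucleophilic ring carbon, C3, corresponds to C6 of unit 4, and its methyl carbon to C4a.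

## Retrosynthesis

**30 from 29.** No skeletal bond is cut. The nineteen benzyl ethers and three aryl bromides of 29 fall in one hydrogenolysis, so no acid or base touches the free tetramer.

**29 to 28 and 21 (C4 of unit 2 to C8 of unit 3).** The central bond is cut last because it is the only 4→8 bond, the regiochemistry that cation chemistry gives by itself, and because it halves the molecule. Cutting a 4→6 bond last would leave two comparable C6 positions competing in a trimer. The forward step needs a C4 cation on unit 2 of dimer 28 and a single reactive carbon in dimer 21. In 28 the cation is stored as an aryl sulfide. In 21, C8 of unit 4 is capped with bromine, which leaves C8 of unit 3 as the preferred site.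

**28 to 22 and 27 (C4 of unit 1 to C6 of unit 2).** Bromine on C8 of 27 leaves C6 as its only nucleophilic carbon. Bromine on C8 of 22 stops 22 from attacking its own cation. The 2-ethoxyethyl ether of 22 is ionised by an oxophilic Lewis acid that leaves the sulfide of 27 alone. Electrophile 22 comes from 3 by bromination, and 3 from (−)-epicatechin (1) via 2. Nucleophile 27 comes from (−)-epiafzelechin (23) via 24, 25 and 26.

**21 to 17 (O1–C2 of unit 4).** Ring C of unit 4 is opened at the benzylic C–O bond, giving 20, 19, 18 and 17 in turn. Forward, the phenol on C8a displaces an activated C2 hydroxyl with inversion (Mitsunobu reaction). The open chain must therefore be the anti diol derivative with C2 epimeric to the target. The two phenols of 17 are told apart by what flanks them: the C5 hydroxyl sits between unit 3 and the chain, the C8a hydroxyl beside C8. Bromine is placed on C8 at the diphenol stage (17 to 18), where this ring is far more electron-rich than any benzyl ether ring.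

**17 to 15 (key step: C4a–C5, ring A of unit 4).** A direct Friedel–Crafts cut of the C6–C4 bond would ask a ring A with C8 free to react at C6. Instead ring A is taken apart to pyrone 15, in which the bond to unit 3 already exists at pyrone C3. The precursor has no arene at this site and no regiochemical choice. Forward, an alkoxide opens the lactone, and the ketone enolate of the former side-chain methylene closes onto the ester carbon; the ring then aromatises. Benzyloxide is used in place of a smaller alkoxide, so that exchange at the benzyloxy-bearing vinylogous carbon changes nothing.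

**15 to 5 and 12 (bond between future C4a and C4).** Pyrone 15 is the benzyl ether of 14. Compound 14 is cut between the two methylenes of its side chain into the dianion of 5 and triflate 13, made from alcohol 12. C3 of 5 is blocked, so only the 6-methyl group is deprotonated. A triflate is chosen because the carbon is β to an alkoxy-bearing branch.

**5 to 4 and 3 (pyrone C3 to C4 of unit 3).** Lactone 4 is cheap and can be used in excess against the cation from 3, which suppresses self-condensation of 3. Doing this step before the chain is attached keeps the benzylic silyl ether of 12 away from the Lewis acid.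

**12 to 8 and 9.** The anti relation of the two oxygens and the ready-made benzyl ether on the future C3 point to an anti-selective glycolate aldol. Imide 8 (from auxiliary 6 and acid chloride 7) and aldehyde 9 give 10; silylation gives 11, and reductive removal of the auxiliary gives 12.

## Roads not taken

**Alternative 1: bicyclic ketal detour.**
- Cut: ring C of unit 1 is dissected rather than taken from epicatechin; a C3–O bond and an extra C2–O7 bond to unit 2 are formed together.
- Forward key step: dimethyldioxirane would epoxidise a C2=C3 enol ether in ring C of unit 1 anti to the C4 aryl group, and the O7 phenol of unit 2 would open the epoxide at C2, giving the doubly linked ketal A1.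
- Merits: one existing centre (C4) dictates C3 and C2 in a single operation. The second link also proves that unit 1 sits on C6, which the chosen plan secures only through a bromine cap (step 20). On that point this road is stronger.
- Weak points: the target is singly linked, so the C2–O7 bond must later be reduced with hydride entering C2 from the one face that gives 2,3-cis, and no element is evident to enforce that. The flavene substrate discards the two stereocentres that epicatechin supplies. Only one of the two 4→6 junctions is addressed, and unit 2 still needs a leaving group at C4.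
- Comparison: the chosen plan takes C2 and C3 of unit 1 from the natural product and spends three short steps on the upper 4→6 bond.

**Alternative 2: benzannulation writes ring A of unit 2.**
- Cut: three bonds of ring A of unit 2 (C4a–C8a, C5–C6, C8–C8a).
- Forward key step: heating a cyclobutenone ring on C4 of unit 1 with a siloxyalkyne terminus of the cinnamyl chain would run an electrocyclic opening, a ketene–alkyne cycloaddition and a 6π closure to phenol A2.
- Merits: like the chosen plan it builds the ring around a pre-set 4→6 bond. It is better in one respect: only the phenol at the future O1 is free in A2, so ring C closure has no phenol choice. The chosen plan has two free phenols in 17 and must rely on their different surroundings (step 13) or on a protecting-group detour.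
- Weak points: unit 2 is an internal unit. After the benzannulation its ring C still has to be built with 2,3-cis configuration, and its C4 must then be oxidised to a leaving group in a dimer that holds a more easily oxidised diarylmethine in unit 1. Both reaction partners are sensitive and need several steps.
- Comparison: the chosen plan applies the same logic to the terminal unit 4, which needs no C4 activation, and starts from a commercial pyrone.

**Alternative 3: oxa-Povarov union.**
- Cut: C2–C3 and C4–C4a of unit 2, so that ring C of unit 2 forms between the two halves.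
- Forward key step: SnCl4 would ionise an acetal on the ring A phenol oxygen of the upper fragment. The oxocarbenium ion would be captured at C2 by an enol benzoate double bond on C8 of unit 3, and ring A would close on the C4 cation, giving A3.
- Merits: it is the most convergent road and the shortest on paper. It needs no epiafzelechin and avoids the hindered dimer–dimer coupling of step 21. These are real advantages.
- Weak points: C2, C3 and C4 of unit 2 are created at once, with no nearby element to fix their sense relative to units 1 and 3. The required 2,3-cis-3,4-trans pattern depends on enol ester geometry and on endo or exo approach. The electron-rich rings invite Friedel–Crafts diversion of the oxocarbenium ion.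
- Comparison: the chosen plan is longer, but every stereocentre has a defined origin: natural flavanols, an auxiliary on a small fragment, or trans attack on a C4 cation.

Key step: step 10

Assumption 1: (−)-epiafzelechin (23) is taken as a purchasable natural flavan-3-ol, like (−)-epicatechin.

Assumption 2: in step 5 the thiocarbonyl-chelated titanium enolate is taken to react on the face away from the auxiliary benzyl group, so the (R)-auxiliary is specified; if the sense were the opposite, the (S)-auxiliary would lead to the same alcohol 12.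

## Route

Step 1
Reactants: 1 (−)-epicatechin
Product: 2 3,5,7,3',4'-penta-O-benzyl-(−)-epicatechin
Conditions: BnBr, NaH, DMF, −20 °C → rt
Reagents that add atoms: benzyl bromide, BrCc1ccccc1
Why: Williamson etherification of the four phenoxides and the C3 alkoxide; fast O-alkylation at low temperature leaves C2 and C3 untouched.

Step 2
Reactants: 2 3,5,7,3',4'-penta-O-benzyl-(−)-epicatechin
Product: 3 3,5,7,3',4'-penta-O-benzyl-4β-(2-ethoxyethoxy)epicatechin (2,3-cis, 3,4-trans)
Conditions: DDQ, 2-ethoxyethanol, CH2Cl2, rt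
Reagents that add atoms: 2-ethoxyethanol, CCOCCO
Why: DDQ benzylic oxidation; hydride abstraction at C4 gives a cation stabilised by the ring A oxygens, and the alcohol adds anti to the C3 benzyloxy group, which sets the 3,4-trans centre.

Step 3
Reactants: 3 3,5,7,3',4'-penta-O-benzyl-4β-(2-ethoxyethoxy)epicatechin; 4 triacetic acid lactone (4-hydroxy-6-methyl-2H-pyran-2-one, fivefold excess)
Product: 5 4-hydroxy-6-methyl-3-(3,5,7,3',4'-penta-O-benzylepicatechin-4β-yl)-2H-pyran-2-one
Conditions: TMSOTf (0.2 equiv), CH2Cl2–THF, −78 → −30 °C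
Reagents that add atoms: none
Why: Friedel–Crafts-type C-alkylation of a 4-hydroxy-2-pyrone by a benzylic cation; C3 is the only nucleophilic carbon of 4, O-alkylation is reversible under the acid, attack anti to the C3 benzyloxy group sets C4 of unit 3 (3,4-trans), and excess 4 outruns attack by ring A of 3.

Step 4
Reactants: 6 (R)-4-benzyl-1,3-oxazolidine-2-thione; 7 benzyloxyacetyl chloride
Product: 8 (R)-4-benzyl-3-[(benzyloxy)acetyl]-1,3-oxazolidine-2-thione
Conditions: Et3N, CH2Cl2, 0 °C
Reagents that add atoms: none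
Why: N-acylation of the auxiliary by an acid chloride, a standard preparation of N-glycolyl oxazolidinethiones.

Step 5
Reactants: 8 (R)-4-benzyl-3-[(benzyloxy)acetyl]-1,3-oxazolidine-2-thione; 9 3,4-bis(benzyloxy)benzaldehyde
Product: 10 (R)-4-benzyl-3-[(2S,3S)-2-(benzyloxy)-3-[3,4-bis(benzyloxy)phenyl]-3-hydroxypropanoyl]-1,3-oxazolidine-2-thione (2,3-anti)
Conditions: TiCl4, i-Pr2NEt, CH2Cl2, −78 °C; then 9 premixed with TiCl4, −78 °C
Reagents that add atoms: none
Why: anti-selective titanium glycolate aldol of an N-glycolyl oxazolidinethione; the chelated Z-enolate meets the TiCl4-bound aldehyde in an open transition state, the auxiliary benzyl group fixes the enolate face (C2) and the antiperiplanar approach gives the anti carbinol (C3).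

Step 6
Reactants: 10 (R)-4-benzyl-3-[(2S,3S)-2-(benzyloxy)-3-[3,4-bis(benzyloxy)phenyl]-3-hydroxypropanoyl]-1,3-oxazolidine-2-thione
Product: 11 the 3-O-tert-butyldimethylsilyl ether of 10
Conditions: TBSOTf, 2,6-lutidine, CH2Cl2, −78 → 0 °C
Reagents that add atoms: tert-butyldimethylsilyl trifluoromethanesulfonate, CC(C)(C)[Si](C)(C)OS(=O)(=O)C(F)(F)F
Why: silylation of a secondary alcohol with a silyl triflate and a hindered base; non-basic conditions avoid retro-aldol cleavage.

Step 7
Reactants: 11 the 3-O-tert-butyldimethylsilyl ether of 10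
Product: 12 (2R,3S)-2-(benzyloxy)-3-[3,4-bis(benzyloxy)phenyl]-3-[(tert-butyldimethylsilyl)oxy]propan-1-ol
Conditions: LiBH4, MeOH (1 equiv), THF, 0 °C
Reagents that add atoms: none
Why: reductive cleavage of the activated N-acyl oxazolidinethione to the primary alcohol with release of the auxiliary; ethers and both stereocentres are untouched.

Step 8
Reactants: 12 (2R,3S)-2-(benzyloxy)-3-[3,4-bis(benzyloxy)phenyl]-3-[(tert-butyldimethylsilyl)oxy]propan-1-ol; 5 4-hydroxy-6-methyl-3-(3,5,7,3',4'-penta-O-benzylepicatechin-4β-yl)-2H-pyran-2-one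
Product: 14 6-[(3R,4S)-3-(benzyloxy)-4-[3,4-bis(benzyloxy)phenyl]-4-[(tert-butyldimethylsilyl)oxy]butyl]-4-hydroxy-3-(penta-O-benzylepicatechin-4β-yl)-2H-pyran-2-one, via primary triflate 13 (not isolated)
Conditions: 12, Tf2O, 2,6-lutidine, CH2Cl2, −78 °C, cold hexane filtration; 5, LiN(i-Pr)2 (2.2 equiv), THF–DMPU, −78 °C; then 13, −78 → −40 °C
Reagents that add atoms: none
Why: alkylation of a 4-hydroxy-6-methyl-2-pyrone dianion at the methyl carbon, the γ-alkylation known for 1,3-dicarbonyl dianions; C3 is blocked, and the triflate makes the SN2 step fast enough at −78 °C despite the β-alkoxy branch.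

Step 9
Reactants: 14 6-[(3R,4S)-3-(benzyloxy)-4-[3,4-bis(benzyloxy)phenyl]-4-[(tert-butyldimethylsilyl)oxy]butyl]-4-hydroxy-3-(penta-O-benzylepicatechin-4β-yl)-2H-pyran-2-one
Product: 15 the 4-O-benzyl ether of 14 (4-benzyloxy-2-pyrone)
Conditions: BnBr, K2CO3, DMF, rt
Reagents that add atoms: benzyl bromide, BrCc1ccccc1
Why: O-alkylation of a 4-hydroxy-2-pyrone under carbonate conditions gives the 4-alkoxy-2-pyrone; C3 is substituted, so C-benzylation cannot compete.

Step 10
Reactants: 15 the 4-O-benzyl ether of 14 (4-benzyloxy-2-pyrone)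
Product: 17 5-(benzyloxy)-2-[(2R,3S)-2-(benzyloxy)-3-[3,4-bis(benzyloxy)phenyl]-3-[(tert-butyldimethylsilyl)oxy]propyl]-4-(penta-O-benzylepicatechin-4β-yl)benzene-1,3-diol, via ring-opened benzyl keto ester 16 (not isolated)
Conditions: BnONa (1 M in BnOH, 5 equiv), THF, 60 °C, argon; aq. NH4Cl
Reagents that add atoms: none
Why: Benzyloxide adds to the lactone carbonyl and opens 15 to keto ester 16, in which the enol ether double bond keeps the ester and the ketone-bearing methylene cis. The ketone enolate at the former side-chain methylene attacks the ester carbon, benzyloxide leaves, and the cyclohexenedione tautomerises to the diphenoxide of 17; pyrone C3 becomes C6 of unit 4, the lactone carbonyl becomes C5–OH, the ring oxygen becomes the C8a oxygen and the side-chain methylene becomes C4a. The closest known reaction is the base-induced conversion of 4-alkoxy-6-alkyl-2-pyrones into phloroglucinol monoethers by ring opening and intramolecular Claisen condensation. Ring A closes in a 6-(enolendo)-exo-trig mode. No stereocentre is formed, and the chain centres are safe because the benzyloxy carbon is γ to the ketone and cannot undergo β-elimination or enolisation. The step needs carbon rather than oxygen attack of the enolate on the ester: relactonisation is reversible, whereas the Claisen path ends in an aromatic diphenoxide. Benzyloxide makes alkoxide exchange at the vinylogous benzyloxy carbon degenerate, so the C7 ether stays hydrogenolysable.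

Step 11
Reactants: 17 5-(benzyloxy)-2-[(2R,3S)-2-(benzyloxy)-3-[3,4-bis(benzyloxy)phenyl]-3-[(tert-butyldimethylsilyl)oxy]propyl]-4-(penta-O-benzylepicatechin-4β-yl)benzene-1,3-diol
Product: 18 the 6-bromo derivative of 17 (bromine between the C1 hydroxyl and the benzyloxy group; future C8 of unit 4)
Conditions: NBS (1.0 equiv), CH2Cl2, −78 °C
Reagents that add atoms: N-bromosuccinimide, O=C1CCC(=O)N1Br
Why: electrophilic aromatic bromination; the ring with two free hydroxyls is the most electron-rich arene present and has one free carbon, ortho and para to those hydroxyls.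

Step 12
Reactants: 18 the 6-bromo derivative of 17
Product: 19 6-bromo-5-(benzyloxy)-2-[(2R,3S)-2-(benzyloxy)-3-[3,4-bis(benzyloxy)phenyl]-3-hydroxypropyl]-4-(penta-O-benzylepicatechin-4β-yl)benzene-1,3-diol
Conditions: Bu4NF, AcOH, THF, 0 °C → rt
Reagents that add atoms: none
Why: fluoride cleavage of the secondary silyl ether; acetic acid buffers the phenoxides.

Step 13
Reactants: 19 6-bromo-5-(benzyloxy)-2-[(2R,3S)-2-(benzyloxy)-3-[3,4-bis(benzyloxy)phenyl]-3-hydroxypropyl]-4-(penta-O-benzylepicatechin-4β-yl)benzene-1,3-diol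
Product: 20 3,7,3',4'-tetra-O-benzyl-8-bromo-6-(penta-O-benzylepicatechin-4β-yl)-(−)-epicatechin (5-OH free)
Conditions: PPh3, DIAD, toluene, 0 °C → rt
Reagents that add atoms: none
Why: intramolecular Mitsunobu etherification (6-exo-tet); SN2 displacement of the oxyphosphonium group inverts C2 from S to R and gives the 2,3-cis flavan, and the more acidic, less crowded phenol next to bromine reacts rather than the one wedged between unit 3 and the chain.

Step 14
Reactants: 20 3,7,3',4'-tetra-O-benzyl-8-bromo-6-(penta-O-benzylepicatechin-4β-yl)-(−)-epicatechin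
Product: 21 3,5,7,3',4'-penta-O-benzyl-8-bromo-6-(penta-O-benzylepicatechin-4β-yl)-(−)-epicatechin (lower dimer, unit 3–unit 4)
Conditions: BnBr, K2CO3, DMF, 50 °C
Reagents that add atoms: benzyl bromide, BrCc1ccccc1
Why: Williamson etherification of the remaining hindered phenol, so that no free phenol meets the halonium reagent of step 21.

Step 15
Reactants: 3 3,5,7,3',4'-penta-O-benzyl-4β-(2-ethoxyethoxy)epicatechin
Product: 22 3,5,7,3',4'-penta-O-benzyl-8-bromo-4β-(2-ethoxyethoxy)epicatechin
Conditions: NBS, CH2Cl2, −78 → −20 °C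
Reagents that add atoms: N-bromosuccinimide, O=C1CCC(=O)N1Br
Why: electrophilic bromination of a 5,7-dialkoxyflavan goes to C8, as known for benzylated flavan-3-ols.

Step 16
Reactants: 23 (−)-epiafzelechin
Product: 24 3,5,7,4'-tetra-O-benzyl-(−)-epiafzelechin
Conditions: BnBr, NaH, DMF, −20 °C → rt
Reagents that add atoms: benzyl bromide, BrCc1ccccc1
Why: Williamson etherification as in step 1.

Step 17
Reactants: 24 3,5,7,4'-tetra-O-benzyl-(−)-epiafzelechin
Product: 25 3,5,7,4'-tetra-O-benzyl-8-bromo-(−)-epiafzelechin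
Conditions: NBS, CH2Cl2, −78 → 0 °C
Reagents that add atoms: N-bromosuccinimide, O=C1CCC(=O)N1Br
Why: C8-selective bromination as in step 15; the bromine later leaves C6 as the only nucleophilic carbon of unit 2.

Step 18
Reactants: 25 3,5,7,4'-tetra-O-benzyl-8-bromo-(−)-epiafzelechin
Product: 26 3,5,7,4'-tetra-O-benzyl-8-bromo-4β-(2-ethoxyethoxy)epiafzelechin (3,4-trans)
Conditions: DDQ, 2-ethoxyethanol, CH2Cl2, rt
Reagents that add atoms: 2-ethoxyethanol, CCOCCO
Why: DDQ benzylic oxidation at C4 with trans capture by the alcohol, as in step 2.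

Step 19
Reactants: 26 3,5,7,4'-tetra-O-benzyl-8-bromo-4β-(2-ethoxyethoxy)epiafzelechin
Product: 27 3,5,7,4'-tetra-O-benzyl-8-bromo-4β-[(2,6-dimethylphenyl)sulfanyl]epiafzelechin (3,4-trans)
Conditions: 2,6-Me2C6H3SH, TMSOTf (0.2 equiv), CH2Cl2, −78 → −40 °C
Reagents that add atoms: 2,6-dimethylbenzenethiol, Cc1cccc(C)c1S
Why: Lewis-acid ionisation of the C4 ether and capture of the cation by the thiol anti to the C3 benzyloxy group; the sulfide is a C4 leaving group that oxophilic Lewis acids do not activate.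

Step 20
Reactants: 22 3,5,7,3',4'-penta-O-benzyl-8-bromo-4β-(2-ethoxyethoxy)epicatechin; 27 3,5,7,4'-tetra-O-benzyl-8-bromo-4β-[(2,6-dimethylphenyl)sulfanyl]epiafzelechin
Product: 28 3,5,7,4'-tetra-O-benzyl-8-bromo-4β-[(2,6-dimethylphenyl)sulfanyl]-6-(3,5,7,3',4'-penta-O-benzyl-8-bromoepicatechin-4β-yl)epiafzelechin (upper dimer, unit 1–unit 2)
Conditions: TMSOTf (0.2 equiv), CH2Cl2, −78 → −40 °C
Reagents that add atoms: none
Why: Friedel–Crafts coupling of a flavan C4 cation with a ring A; bromine blocks C8 of 27 so C6 reacts, bromine on 22 prevents self-condensation, the sulfide stays intact, and attack anti to the C3 benzyloxy group sets C4 of unit 1 (3,4-trans).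

Step 21
Reactants: 28 upper dimer (unit 1–unit 2, C4 sulfide); 21 lower dimer (unit 3–unit 4)
Product: 29 nonadeca-O-benzyl-8,8,8-tribromo tetramer (bromine on C8 of units 1, 2 and 4): benzylated epicatechin-(4β→6)-epiafzelechin-(4β→8)-epicatechin-(4β→6)-epicatechin
Conditions: NIS, 4 Å molecular sieves, CH2Cl2, −78 → −30 °C
Reagents that add atoms: none
Why: thiophilic activation of the C4 aryl sulfide by an iodonium source gives the C4 cation of unit 2, which is captured by C8 of unit 3 (C8 of unit 4 is brominated, and C6 of unit 3 lies between two benzyloxy groups); attack anti to the C3 benzyloxy group sets C4 of unit 2 (3,4-trans).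

Step 22
Reactants: 29 nonadeca-O-benzyl-8,8,8-tribromo tetramer
Product: 30 epicatechin-(4β→6)-epiafzelechin-(4β→8)-epicatechin-(4β→6)-epicatechin (CNP0103636.1)
Conditions: H2 (1 atm), Pd(OH)2/C, Et3N, THF–MeOH–H2O, rt
Reagents that add atoms: none
Why: hydrogenolysis of the benzyl ethers together with hydrodebromination of the three aryl bromides; triethylamine takes up the HBr so the acid-labile interflavan bonds and all stereocentres are preserved.

## Compound list

1 | (−)-epicatechin | O[C@@H]1Cc2c(O)cc(O)cc2O[C@@H]1c1ccc(O)c(O)c1 | starting material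
2 | 3,5,7,3',4'-penta-O-benzyl-(−)-epicatechin | c9ccccc9CO[C@@H]1Cc2c(OCc9ccccc9)cc(OCc9ccccc9)cc2O[C@@H]1c1ccc(OCc9ccccc9)c(OCc9ccccc9)c1 | intermediate
3 | 3,5,7,3',4'-penta-O-benzyl-4β-(2-ethoxyethoxy)epicatechin | CCOCCO[C@H]1c2c(OCc9ccccc9)cc(OCc9ccccc9)cc2O[C@H](c2ccc(OCc9ccccc9)c(OCc9ccccc9)c2)[C@@H]1OCc9ccccc9 | intermediate
4 | triacetic acid lactone | CC1=CC(O)=CC(=O)O1 | starting material
5 | 4-hydroxy-6-methyl-3-(penta-O-benzylepicatechin-4β-yl)-2H-pyran-2-one | CC1=CC(O)=C([C@H]2c3c(OCc9ccccc9)cc(OCc9ccccc9)cc3O[C@H](c3ccc(OCc9ccccc9)c(OCc9ccccc9)c3)[C@@H]2OCc9ccccc9)C(=O)O1 | intermediate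
6 | (R)-4-benzyl-1,3-oxazolidine-2-thione | S=C1N[C@H](Cc2ccccc2)CO1 | starting material
7 | benzyloxyacetyl chloride | O=C(Cl)COCc1ccccc1 | starting material
8 | (R)-4-benzyl-3-[(benzyloxy)acetyl]-1,3-oxazolidine-2-thione | O=C(COCc1ccccc1)N1[C@H](Cc2ccccc2)COC1=S | intermediate
9 | 3,4-bis(benzyloxy)benzaldehyde | O=Cc1ccc(OCc2ccccc2)c(OCc2ccccc2)c1 | starting material
10 | (R)-4-benzyl-3-[(2S,3S)-2-(benzyloxy)-3-[3,4-bis(benzyloxy)phenyl]-3-hydroxypropanoyl]-1,3-oxazolidine-2-thione | O=C([C@@H](OCc9ccccc9)[C@@H](O)c1ccc(OCc9ccccc9)c(OCc9ccccc9)c1)N1[C@H](Cc2ccccc2)COC1=S | intermediate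
11 | 3-O-tert-butyldimethylsilyl ether of 10 | O=C([C@@H](OCc9ccccc9)[C@@H](O[Si](C)(C)C(C)(C)C)c1ccc(OCc9ccccc9)c(OCc9ccccc9)c1)N1[C@H](Cc2ccccc2)COC1=S | intermediate
12 | (2R,3S)-2-(benzyloxy)-3-[3,4-bis(benzyloxy)phenyl]-3-[(tert-butyldimethylsilyl)oxy]propan-1-ol | OC[C@@H](OCc9ccccc9)[C@@H](O[Si](C)(C)C(C)(C)C)c1ccc(OCc9ccccc9)c(OCc9ccccc9)c1 | intermediate
13 | (2R,3S)-2-(benzyloxy)-3-[3,4-bis(benzyloxy)phenyl]-3-[(tert-butyldimethylsilyl)oxy]propyl trifluoromethanesulfonate | O=S(=O)(OC[C@@H](OCc9ccccc9)[C@@H](O[Si](C)(C)C(C)(C)C)c1ccc(OCc9ccccc9)c(OCc9ccccc9)c1)C(F)(F)F | intermediate (not isolated)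
14 | 6-[(3R,4S)-3-(benzyloxy)-4-[3,4-bis(benzyloxy)phenyl]-4-[(tert-butyldimethylsilyl)oxy]butyl]-4-hydroxy-3-(penta-O-benzylepicatechin-4β-yl)-2H-pyran-2-one | O=C1OC(CC[C@@H](OCc9ccccc9)[C@@H](O[Si](C)(C)C(C)(C)C)c5ccc(OCc9ccccc9)c(OCc9ccccc9)c5)=CC(O)=C1[C@H]4c5c(OCc9ccccc9)cc(OCc9ccccc9)cc5O[C@H](c5ccc(OCc9ccccc9)c(OCc9ccccc9)c5)[C@@H]4OCc9ccccc9 | intermediate
15 | 4-O-benzyl ether of 14 | O=C1OC(CC[C@@H](OCc9ccccc9)[C@@H](O[Si](C)(C)C(C)(C)C)c5ccc(OCc9ccccc9)c(OCc9ccccc9)c5)=CC(OCc9ccccc9)=C1[C@H]4c5c(OCc9ccccc9)cc(OCc9ccccc9)cc5O[C@H](c5ccc(OCc9ccccc9)c(OCc9ccccc9)c5)[C@@H]4OCc9ccccc9 | intermediate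
16 | benzyl (2E,8R,9S)-3,8-bis(benzyloxy)-9-[3,4-bis(benzyloxy)phenyl]-9-[(tert-butyldimethylsilyl)oxy]-5-oxo-2-(penta-O-benzylepicatechin-4β-yl)non-2-enoate | O=C(OCc9ccccc9)/C(=C(/OCc9ccccc9)CC(=O)CC[C@@H](OCc9ccccc9)[C@@H](O[Si](C)(C)C(C)(C)C)c5ccc(OCc9ccccc9)c(OCc9ccccc9)c5)[C@H]4c5c(OCc9ccccc9)cc(OCc9ccccc9)cc5O[C@H](c5ccc(OCc9ccccc9)c(OCc9ccccc9)c5)[C@@H]4OCc9ccccc9 | intermediate (not isolated)
17 | 5-(benzyloxy)-2-[(2R,3S)-2-(benzyloxy)-3-[3,4-bis(benzyloxy)phenyl]-3-[(tert-butyldimethylsilyl)oxy]propyl]-4-(penta-O-benzylepicatechin-4β-yl)benzene-1,3-diol | Oc1cc(OCc9ccccc9)c([C@H]4c5c(OCc9ccccc9)cc(OCc9ccccc9)cc5O[C@H](c5ccc(OCc9ccccc9)c(OCc9ccccc9)c5)[C@@H]4OCc9ccccc9)c(O)c1C[C@@H](OCc9ccccc9)[C@@H](O[Si](C)(C)C(C)(C)C)c5ccc(OCc9ccccc9)c(OCc9ccccc9)c5 | intermediate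
18 | 6-bromo derivative of 17 | Oc1c(Br)c(OCc9ccccc9)c([C@H]4c5c(OCc9ccccc9)cc(OCc9ccccc9)cc5O[C@H](c5ccc(OCc9ccccc9)c(OCc9ccccc9)c5)[C@@H]4OCc9ccccc9)c(O)c1C[C@@H](OCc9ccccc9)[C@@H](O[Si](C)(C)C(C)(C)C)c5ccc(OCc9ccccc9)c(OCc9ccccc9)c5 | intermediate
19 | desilylated carbinol of 18, (2R,3S)-3-hydroxypropyl chain | Oc1c(Br)c(OCc9ccccc9)c([C@H]4c5c(OCc9ccccc9)cc(OCc9ccccc9)cc5O[C@H](c5ccc(OCc9ccccc9)c(OCc9ccccc9)c5)[C@@H]4OCc9ccccc9)c(O)c1C[C@@H](OCc9ccccc9)[C@@H](O)c5ccc(OCc9ccccc9)c(OCc9ccccc9)c5 | intermediate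
20 | 3,7,3',4'-tetra-O-benzyl-8-bromo-6-(penta-O-benzylepicatechin-4β-yl)-(−)-epicatechin | Oc1c2C[C@@H](OCc9ccccc9)[C@@H](c3ccc(OCc9ccccc9)c(OCc9ccccc9)c3)Oc2c(Br)c(OCc9ccccc9)c1[C@H]4c5c(OCc9ccccc9)cc(OCc9ccccc9)cc5O[C@H](c5ccc(OCc9ccccc9)c(OCc9ccccc9)c5)[C@@H]4OCc9ccccc9 | intermediate
21 | 3,5,7,3',4'-penta-O-benzyl-8-bromo-6-(penta-O-benzylepicatechin-4β-yl)-(−)-epicatechin | c9ccccc9COc1c2C[C@@H](OCc9ccccc9)[C@@H](c3ccc(OCc9ccccc9)c(OCc9ccccc9)c3)Oc2c(Br)c(OCc9ccccc9)c1[C@H]4c5c(OCc9ccccc9)cc(OCc9ccccc9)cc5O[C@H](c5ccc(OCc9ccccc9)c(OCc9ccccc9)c5)[C@@H]4OCc9ccccc9 | intermediate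
22 | 3,5,7,3',4'-penta-O-benzyl-8-bromo-4β-(2-ethoxyethoxy)epicatechin | CCOCCO[C@H]1c2c(OCc9ccccc9)cc(OCc9ccccc9)c(Br)c2O[C@H](c2ccc(OCc9ccccc9)c(OCc9ccccc9)c2)[C@@H]1OCc9ccccc9 | intermediate
23 | (−)-epiafzelechin | O[C@@H]1Cc2c(O)cc(O)cc2O[C@@H]1c1ccc(O)cc1 | starting material
24 | 3,5,7,4'-tetra-O-benzyl-(−)-epiafzelechin | c9ccccc9CO[C@@H]1Cc2c(OCc9ccccc9)cc(OCc9ccccc9)cc2O[C@@H]1c1ccc(OCc9ccccc9)cc1 | intermediate
25 | 3,5,7,4'-tetra-O-benzyl-8-bromo-(−)-epiafzelechin | c9ccccc9CO[C@@H]1Cc2c(OCc9ccccc9)cc(OCc9ccccc9)c(Br)c2O[C@@H]1c1ccc(OCc9ccccc9)cc1 | intermediate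
26 | 3,5,7,4'-tetra-O-benzyl-8-bromo-4β-(2-ethoxyethoxy)epiafzelechin | CCOCCO[C@H]1c2c(OCc9ccccc9)cc(OCc9ccccc9)c(Br)c2O[C@H](c2ccc(OCc9ccccc9)cc2)[C@@H]1OCc9ccccc9 | intermediate
27 | 3,5,7,4'-tetra-O-benzyl-8-bromo-4β-[(2,6-dimethylphenyl)sulfanyl]epiafzelechin | Cc1cccc(C)c1S[C@H]2c3c(OCc9ccccc9)cc(OCc9ccccc9)c(Br)c3O[C@H](c3ccc(OCc9ccccc9)cc3)[C@@H]2OCc9ccccc9 | intermediate
28 | 3,5,7,4'-tetra-O-benzyl-8-bromo-4β-[(2,6-dimethylphenyl)sulfanyl]-6-(3,5,7,3',4'-penta-O-benzyl-8-bromoepicatechin-4β-yl)epiafzelechin | c9ccccc9COc1ccc([C@H]2Oc3c(Br)c(OCc9ccccc9)c([C@H]4c5c(OCc9ccccc9)cc(OCc9ccccc9)c(Br)c5O[C@H](c5ccc(OCc9ccccc9)c(OCc9ccccc9)c5)[C@@H]4OCc9ccccc9)c(OCc9ccccc9)c3[C@H](Sc6c(C)cccc6C)[C@H]2OCc9ccccc9)cc1 | intermediate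
29 | nonadeca-O-benzyl tetramer with bromine on C8 of units 1, 2 and 4 | c9ccccc9COc1ccc([C@H]2Oc3c(Br)c(OCc9ccccc9)c([C@H]4c5c(OCc9ccccc9)cc(OCc9ccccc9)c(Br)c5O[C@H](c5ccc(OCc9ccccc9)c(OCc9ccccc9)c5)[C@@H]4OCc9ccccc9)c(OCc9ccccc9)c3[C@H](c3c(OCc9ccccc9)cc(OCc9ccccc9)c4c3O[C@H](c3ccc(OCc9ccccc9)c(OCc9ccccc9)c3)[C@H](OCc9ccccc9)[C@H]4c3c(OCc9ccccc9)c(Br)c4c(c3OCc9ccccc9)C[C@@H](OCc9ccccc9)[C@@H](c3ccc(OCc9ccccc9)c(OCc9ccccc9)c3)O4)[C@H]2OCc9ccccc9)cc1 | intermediate
30 | epicatechin-(4β→6)-epiafzelechin-(4β→8)-epicatechin-(4β→6)-epicatechin (CNP0103636.1) | Oc1ccc([C@H]2Oc3cc(O)c([C@H]4c5c(O)cc(O)cc5O[C@H](c5ccc(O)c(O)c5)[C@@H]4O)c(O)c3[C@H](c3c(O)cc(O)c4c3O[C@H](c3ccc(O)c(O)c3)[C@H](O)[C@H]4c3c(O)cc4c(c3O)C[C@@H](O)[C@@H](c3ccc(O)c(O)c3)O4)[C@H]2O)cc1 | target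

## Step count and least certain steps

Total: 22 steps. Longest linear sequence: 13 steps (steps 4–14, then 21 and 22).

**Step 10 (key step).** The Claisen closure may be too slow, because the ester carbon is flanked by the bulky flavanyl group; the opened keto ester would then relactonise or be hydrolysed by traces of water to an unreactive carboxylate. The fallback builds the ring before the crowding substituent is present. It sets out from 12 and 4. The dianion of 4 is alkylated with triflate 13 to give the 6-substituted 4-hydroxy-2-pyrone F1. O-Benzylation gives the 4-benzyloxy-2-pyrone F2. The same benzyloxide treatment, now on an unhindered pyrone, gives the symmetric 2-alkyl-5-benzyloxyresorcinol F3. TMSOTf-catalysed C-alkylation of F3 with 3 at −78 °C gives 17; the two free ring positions of F3 are equivalent, so the constitution is the same whichever reacts. The fallback rejoins the route at 17.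

**Step 8.** SN2 attack at a carbon next to an alkoxy-bearing branch may lose to elimination of triflic acid or to proton transfer that quenches the dianion. The fallback replaces the alkylation by a carbonyl addition followed by deoxygenation. It sets out from 12 and 5. Dess–Martin periodinane oxidises 12 to the aldehyde F4. Benzylation of 5 (BnBr, K2CO3) gives the 4-benzyloxy-6-methyl-2-pyrone F5. Its 6-methyl anion (LiN(i-Pr)2, −78 °C) adds to F4 to give the secondary carbinol F6 as an epimer mixture. 1,1'-Thiocarbonyldiimidazole gives the imidazolylthiocarbonate F7. Barton–McCombie deoxygenation (Bu3SnH, AIBN) removes the new oxygen and gives 15. The fallback rejoins the route at 15.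

**Step 13.** Closure may occur through the wrong phenol, which would place unit 3 on C8 of unit 4. Partial ionisation of the electron-rich benzylic oxyphosphonium intermediate may also erode the inversion at C2. The fallback removes the phenol choice. It sets out from 18. TIPSCl and imidazole silylate the less hindered phenol next to bromine, giving the aryl silyl ether F8. BnBr and K2CO3 benzylate the remaining phenol, giving the benzyl ether F9. Bu4NF removes both silyl groups, giving the phenol carbinol F10, which has one phenol and one hydroxyl. The Mitsunobu closure of F10 gives 21 directly. The fallback rejoins the route at 21.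

**Step 21.** Capture of a crowded dimeric cation by a crowded dimeric nucleophile may be slow. That would leave time for iodination of free ring A positions by the halonium reagent or for attack at C6 of unit 3. The fallback separates ionisation from the halonium source. It sets out from 28. NIS in wet acetone hydrolyses the sulfide to the C4 alcohol F11. F11 and 21 are then coupled with catalytic TMSOTf at −78 °C in a dehydrative Friedel–Crafts reaction, the standard activation of C4 oxygen leaving groups in benzylated flavanols, giving 29. The fallback rejoins the route at 29.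

## Further compounds

F1 | step 10 | 6-[(3R,4S)-3-(benzyloxy)-4-[3,4-bis(benzyloxy)phenyl]-4-[(tert-butyldimethylsilyl)oxy]butyl]-4-hydroxy-2H-pyran-2-one | O=C1OC(CC[C@@H](OCc9ccccc9)[C@@H](O[Si](C)(C)C(C)(C)C)c5ccc(OCc9ccccc9)c(OCc9ccccc9)c5)=CC(O)=C1
F2 | step 10 | 4-(benzyloxy)-6-[(3R,4S)-3-(benzyloxy)-4-[3,4-bis(benzyloxy)phenyl]-4-[(tert-butyldimethylsilyl)oxy]butyl]-2H-pyran-2-one | O=C1OC(CC[C@@H](OCc9ccccc9)[C@@H](O[Si](C)(C)C(C)(C)C)c5ccc(OCc9ccccc9)c(OCc9ccccc9)c5)=CC(OCc9ccccc9)=C1
F3 | step 10 | 5-(benzyloxy)-2-[(2R,3S)-2-(benzyloxy)-3-[3,4-bis(benzyloxy)phenyl]-3-[(tert-butyldimethylsilyl)oxy]propyl]benzene-1,3-diol | Oc1cc(OCc9ccccc9)cc(O)c1C[C@@H](OCc9ccccc9)[C@@H](O[Si](C)(C)C(C)(C)C)c5ccc(OCc9ccccc9)c(OCc9ccccc9)c5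
F4 | step 8 | (2S,3S)-2-(benzyloxy)-3-[3,4-bis(benzyloxy)phenyl]-3-[(tert-butyldimethylsilyl)oxy]propanal | O=C[C@@H](OCc9ccccc9)[C@@H](O[Si](C)(C)C(C)(C)C)c1ccc(OCc9ccccc9)c(OCc9ccccc9)c1
F5 | step 8 | 4-(benzyloxy)-6-methyl-3-(penta-O-benzylepicatechin-4β-yl)-2H-pyran-2-one | CC1=CC(OCc9ccccc9)=C([C@H]2c3c(OCc9ccccc9)cc(OCc9ccccc9)cc3O[C@H](c3ccc(OCc9ccccc9)c(OCc9ccccc9)c3)[C@@H]2OCc9ccccc9)C(=O)O1
F6 | step 8 | 4-(benzyloxy)-6-[(3R,4S)-3-(benzyloxy)-4-[3,4-bis(benzyloxy)phenyl]-4-[(tert-butyldimethylsilyl)oxy]-2-hydroxybutyl]-3-(penta-O-benzylepicatechin-4β-yl)-2H-pyran-2-one (carbinol epimers) | O=C1OC(CC(O)[C@@H](OCc9ccccc9)[C@@H](O[Si](C)(C)C(C)(C)C)c5ccc(OCc9ccccc9)c(OCc9ccccc9)c5)=CC(OCc9ccccc9)=C1[C@H]4c5c(OCc9ccccc9)cc(OCc9ccccc9)cc5O[C@H](c5ccc(OCc9ccccc9)c(OCc9ccccc9)c5)[C@@H]4OCc9ccccc9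
F7 | step 8 | O-(imidazol-1-ylthiocarbonyl) derivative of F6 | O=C1OC(CC(OC(=S)n2ccnc2)[C@@H](OCc9ccccc9)[C@@H](O[Si](C)(C)C(C)(C)C)c5ccc(OCc9ccccc9)c(OCc9ccccc9)c5)=CC(OCc9ccccc9)=C1[C@H]4c5c(OCc9ccccc9)cc(OCc9ccccc9)cc5O[C@H](c5ccc(OCc9ccccc9)c(OCc9ccccc9)c5)[C@@H]4OCc9ccccc9
F8 | step 13 | 18 with the phenol next to bromine as its triisopropylsilyl ether | CC(C)[Si](C(C)C)(C(C)C)Oc1c(Br)c(OCc9ccccc9)c([C@H]4c5c(OCc9ccccc9)cc(OCc9ccccc9)cc5O[C@H](c5ccc(OCc9ccccc9)c(OCc9ccccc9)c5)[C@@H]4OCc9ccccc9)c(O)c1C[C@@H](OCc9ccccc9)[C@@H](O[Si](C)(C)C(C)(C)C)c5ccc(OCc9ccccc9)c(OCc9ccccc9)c5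
F9 | step 13 | benzyl ether of F8 at the remaining phenol | CC(C)[Si](C(C)C)(C(C)C)Oc1c(Br)c(OCc9ccccc9)c([C@H]4c5c(OCc9ccccc9)cc(OCc9ccccc9)cc5O[C@H](c5ccc(OCc9ccccc9)c(OCc9ccccc9)c5)[C@@H]4OCc9ccccc9)c(OCc9ccccc9)c1C[C@@H](OCc9ccccc9)[C@@H](O[Si](C)(C)C(C)(C)C)c5ccc(OCc9ccccc9)c(OCc9ccccc9)c5
F10 | step 13 | 3,5-bis(benzyloxy)-2-bromo-6-[(2R,3S)-2-(benzyloxy)-3-[3,4-bis(benzyloxy)phenyl]-3-hydroxypropyl]-4-(penta-O-benzylepicatechin-4β-yl)phenol | Oc1c(Br)c(OCc9ccccc9)c([C@H]4c5c(OCc9ccccc9)cc(OCc9ccccc9)cc5O[C@H](c5ccc(OCc9ccccc9)c(OCc9ccccc9)c5)[C@@H]4OCc9ccccc9)c(OCc9ccccc9)c1C[C@@H](OCc9ccccc9)[C@@H](O)c5ccc(OCc9ccccc9)c(OCc9ccccc9)c5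
F11 | step 21 | 28 with a 4β-hydroxyl in place of the sulfide on unit 2 | c9ccccc9COc1ccc([C@H]2Oc3c(Br)c(OCc9ccccc9)c([C@H]4c5c(OCc9ccccc9)cc(OCc9ccccc9)c(Br)c5O[C@H](c5ccc(OCc9ccccc9)c(OCc9ccccc9)c5)[C@@H]4OCc9ccccc9)c(OCc9ccccc9)c3[C@H](O)[C@H]2OCc9ccccc9)cc1
A1 | alternative 1 | doubly linked (C4–C6 and C2–O7) bicyclic ketal of benzylated unit 1 on 8-bromo-3,4'-di-O-benzylepiafzelechin, with free 3-OH on unit 1 and free 5-OH on unit 2 | c9ccccc9COc1ccc([C@H]2Oc3c(Br)c(O6)c([C@H]4c5c(OCc9ccccc9)cc(OCc9ccccc9)cc5O[C@]6(c5ccc(OCc9ccccc9)c(OCc9ccccc9)c5)[C@@H]4O)c(O)c3C[C@H]2OCc9ccccc9)cc1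
A2 | alternative 2 | 2-[(E)-3-(4-benzyloxyphenyl)prop-2-enyl]-3,5-bis(triisopropylsilyloxy)-4-(penta-O-benzylepicatechin-4β-yl)phenol | Oc1cc(O[Si](C(C)C)(C(C)C)C(C)C)c([C@H]4c5c(OCc9ccccc9)cc(OCc9ccccc9)cc5O[C@H](c5ccc(OCc9ccccc9)c(OCc9ccccc9)c5)[C@@H]4OCc9ccccc9)c(O[Si](C(C)C)(C(C)C)C(C)C)c1C/C=C/c1ccc(OCc9ccccc9)cc1
A3 | alternative 3 | per-O-benzylated tetramer carrying a 3-O-benzoate on unit 2 | c9ccccc9COc1ccc([C@H]2Oc3cc(OCc9ccccc9)c([C@H]4c5c(OCc9ccccc9)cc(OCc9ccccc9)cc5O[C@H](c5ccc(OCc9ccccc9)c(OCc9ccccc9)c5)[C@@H]4OCc9ccccc9)c(OCc9ccccc9)c3[C@H](c3c(OCc9ccccc9)cc(OCc9ccccc9)c4c3O[C@H](c3ccc(OCc9ccccc9)c(OCc9ccccc9)c3)[C@H](OCc9ccccc9)[C@H]4c3c(OCc9ccccc9)cc4c(c3OCc9ccccc9)C[C@@H](OCc9ccccc9)[C@@H](c3ccc(OCc9ccccc9)c(OCc9ccccc9)c3)O4)[C@H]2OC(=O)c6ccccc6)cc1
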